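**Retrosynthetic overview**

1. Target 19 ⇐ methanolysis of the formate and acetate in 18 ⇐ Baeyer–Villiger replacement of the C4 formyl group by oxygen with retention (from 17) ⇐ acid unmasking of the enone in cycloadduct 15.
2. 15 ⇐ catalytic enantioselective [4+2] of aminosiloxy diene 14 with 2-alkylacrolein 7. This one step forms the only ring (the cyclohexene), the C3–C4 and C5–C6 bonds and both lasting stereocentres.
3. Feature used: in the cyclohex-2-enone ring (C1 ketone, C2=C3, C4 tertiary carbinol bearing the chain, C5 methylene, C6 secondary carbinol cis to the C4 oxygen), C3–C2–C1–C6 with the C6 oxygen map onto a 1-amino-3-siloxy-4-acyloxybutadiene and C4–C5 onto the alkene of a 2-alkylacrolein, whose formyl carbon is later exchanged for the C4 hydroxyl.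
4. 7 ⇐ α-methylenation, oxidation and Z-selective Wittig reaction from 12-bromododecan-1-ol and heptanal; 14 ⇐ silylation, α′-acetoxylation, N-carbamoylation and amine exchange from (E)-4-methoxybut-3-en-2-one and benzylamine.

Key step: step 9

Assumption: the (R,R) antipode of the salen ligand is written for the (3S,4R,6S) adduct; the sense of induction is to be checked on the first run, and the (S,S) complex is used instead if it proves opposite.

**Route**

Step 1
Reactants: 1 12-bromododecan-1-ol
Product: 2 (12-hydroxydodecyl)triphenylphosphonium bromide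
Conditions: PPh3 (1.05 equiv), MeCN, reflux
Reagents that add atoms: triphenylphosphine, c1ccc(cc1)P(c1ccccc1)c1ccccc1
Why: SN2 quaternisation of the phosphine by the unhindered primary bromide (phosphonium salt formation), which the free hydroxyl does not disturb.

Step 2
Reactants: 2 (12-hydroxydodecyl)triphenylphosphonium bromide; 3 heptanal
Product: 5 (Z)-nonadec-12-en-1-ol, via ylide alkoxide 4 (not isolated)
Conditions: NaHMDS (2.1 equiv), THF, −78 → 0 °C; then 3, −78 °C → rt; H2O
Reagents that add atoms: none
Why: Wittig reaction of a non-stabilised ylide under lithium-free conditions, where kinetic formation of the cis-oxaphosphetane should give the Z alkene, the alkoxide being a spectator.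

Step 3
Reactants: 5 (Z)-nonadec-12-en-1-ol
Product: 6 (Z)-nonadec-12-enal
Conditions: TEMPO (10 mol %), PhI(OAc)2 (1.1 equiv), CH2Cl2, rt
Reagents that add atoms: none
Why: Oxoammonium (TEMPO) oxidation of a primary alcohol, which stops at the aldehyde and leaves the isolated Z alkene untouched.

Step 4
Reactants: 6 (Z)-nonadec-12-enal
Product: 7 (Z)-2-methylenenonadec-12-enal
Conditions: aq. CH2O (37 %), pyrrolidine (10 mol %), EtCO2H (10 mol %), i-PrOH, 45 °C
Reagents that add atoms: formaldehyde, C=O
Why: Amine-catalysed Mannich condensation–elimination (α-methylenation of an aldehyde): the enamine of 6 adds to the formaldehyde iminium ion and loss of the amine gives the 2-alkylacrolein.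

Step 5
Reactants: 8 (E)-4-methoxybut-3-en-2-one; 9 benzylamine
Product: 10 (Z)-4-(benzylamino)but-3-en-2-one
Conditions: CH2Cl2, rt
Reagents that add atoms: none
Why: Conjugate addition–elimination (amine exchange) on the β-methoxy enone; the Z enaminone is held by an N–H···O hydrogen bond.

Step 6
Reactants: 10 (Z)-4-(benzylamino)but-3-en-2-one
Product: 11 methyl benzyl[(E)-3-oxobut-1-en-1-yl]carbamate
Conditions: NaHMDS (1.05 equiv), THF, −78 °C; ClCO2Me, −78 → 0 °C
Reagents that add atoms: methyl chloroformate, COC(=O)Cl
Why: N-Acylation of the sodium aza-enolate by the chloroformate (carbamate formation); without the hydrogen bond the push–pull alkene should settle in the E form.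

Step 7
Reactants: 11 methyl benzyl[(E)-3-oxobut-1-en-1-yl]carbamate
Product: 13 methyl benzyl[(E)-4-acetoxy-3-oxobut-1-en-1-yl]carbamate, via trimethylsilyl dienol ether 12 (not isolated)
Conditions: LiHMDS, TMSCl, THF, −78 °C; solvent exchange; Pb(OAc)4 (1.1 equiv), CH2Cl2, −40 → 0 °C; aq. NaHCO3
Reagents that add atoms: lead tetraacetate, CC(=O)O[Pb](OC(C)=O)(OC(C)=O)OC(C)=O
Why: Kinetic enolisation at the only enolisable carbon gives the 2-siloxydiene, whose terminal carbon (the most nucleophilic site) is acetoxylated by lead tetraacetate in a Rubottom-type oxidation of a siloxydiene to an α′-acetoxy enone.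

Step 8
Reactants: 13 methyl benzyl[(E)-4-acetoxy-3-oxobut-1-en-1-yl]carbamate
Product: 14 methyl benzyl[(1E,3Z)-4-acetoxy-3-(tert-butyldimethylsilyloxy)buta-1,3-dien-1-yl]carbamate
Conditions: TBSOTf (1.2 equiv), Et3N (2 equiv), Et2O, −78 → 0 °C
Reagents that add atoms: tert-butyldimethylsilyl trifluoromethanesulfonate, CC(C)(C)[Si](C)(C)OS(=O)(=O)C(F)(F)F
Why: Soft enolisation (silyl triflate–amine enol silylation) toward the more acidic acetoxymethylene; as with other α-oxygenated ketones the isomer with acetoxy cis to siloxy (3Z, acetoxy pointing outward) should prevail because it avoids a clash between the acetoxy and vinyl groups.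

Step 9
Reactants: 14 methyl benzyl[(1E,3Z)-4-acetoxy-3-(tert-butyldimethylsilyloxy)buta-1,3-dien-1-yl]carbamate; 7 (Z)-2-methylenenonadec-12-enal
Product: 15 methyl benzyl[(1S,4S,6R)-4-acetoxy-3-(tert-butyldimethylsilyloxy)-6-formyl-6-[(Z)-heptadec-10-en-1-yl]cyclohex-2-en-1-yl]carbamate (formyl, acetoxy and nitrogen all on one face)
Conditions: (R,R)-(salen)CrSbF6 (5 mol %; salen = N,N′-bis(3,5-di-tert-butylsalicylidene)-1,2-cyclohexanediamine dianion, trivalent chromium), powdered 4 Å MS, CH2Cl2, −40 °C
Reagents that add atoms: none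
Why: Coordination of the formyl oxygen of 7 to the cationic chromium centre lowers its LUMO, and the diene adds in a concerted yet uneven [4+2] cycloaddition in which the siloxy-activated terminus (future C6) bonds to the acrolein methylene (C5) ahead of the C3–C4 bond, so that nitrogen ends next to the quaternary carbon. The closest known reaction is the salen–chromium-catalysed enantioselective Diels–Alder reaction of 1-(carbamoylamino)-3-siloxybutadienes with 2-alkylacroleins; the terminal acyloxy group is an added substituent of the kind carried by 4-acyloxy-3-siloxy-1-alkoxydienes in Lewis acid cycloadditions. The six-membered carbocycle is closed by suprafacial addition across both components, both new bonds forming in the same step. C4 is fixed by the chiral salen ligand, which exposes one enantioface of the bound acrolein; C3 and C6 follow from the endo placement of the bound formyl group together with the (1E,3Z) diene geometry, whose two outward groups finish on the face of the formyl group, so CHO, OAc and N are all cis. The step needs regioselectivity (secured by the amino/siloxy polarisation of the diene), endo selectivity (secondary overlap of the formyl group, the 2-alkyl chain taking the exo site) and facial selectivity (ligand); any 3E diene cannot easily reach the s-cis form and should stay behind.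

Step 10
Reactants: 15 cycloadduct
Product: 17 (1S,5R)-5-formyl-5-[(Z)-heptadec-10-en-1-yl]-2-oxocyclohex-3-en-1-yl acetate, via carbamato ketone 16 (not isolated)
Conditions: TsOH·H2O (0.5 equiv), MeCN–CH2Cl2 with H2O (2 equiv), 0 °C → rt
Reagents that add atoms: none
Why: Acid-catalysed protodesilylation of the silyl enol ether followed by retro-aza-Michael β-elimination of the carbamate (the reverse of the Brønsted acid-catalysed conjugate addition of carbamates to enones), driven by release of crowding next to the quaternary carbon; C4 has no α-hydrogen and acid enolisation is slow toward the acetoxy-bearing C6, so both stereocentres should hold.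

Step 11
Reactants: 17 (1S,5R)-5-formyl-5-[(Z)-heptadec-10-en-1-yl]-2-oxocyclohex-3-en-1-yl acetate
Product: 18 (1S,5R)-5-(formyloxy)-5-[(Z)-heptadec-10-en-1-yl]-2-oxocyclohex-3-en-1-yl acetate
Conditions: Me3SiOOSiMe3 (2 equiv), TMSOTf (0.2 equiv), 4 Å MS, CH2Cl2, −40 → −20 °C; pH 7 buffer
Reagents that add atoms: bis(trimethylsilyl) peroxide, C[Si](C)(C)OO[Si](C)(C)C
Why: Baeyer–Villiger oxidation through the silyl peroxyacetal (Criegee adduct): the tertiary C4 migrates to oxygen in preference to hydrogen and with retention, and the silyl peroxide–Lewis acid pair is not an epoxidising agent, so the chain alkene and the enone should be left alone.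

Step 12
Reactants: 18 (1S,5R)-5-(formyloxy)-5-[(Z)-heptadec-10-en-1-yl]-2-oxocyclohex-3-en-1-yl acetate
Product: 19 (4R,6S)-4-[(Z)-heptadec-10-en-1-yl]-4,6-dihydroxycyclohex-2-en-1-one
Conditions: Sc(OTf)3 (20 mol %), MeOH–H2O 4:1, 25 °C
Reagents that add atoms: none
Why: Lewis acid-catalysed transesterification: the formate is the most labile ester and the acetate is activated by chelation of scandium between the ketone and ester carbonyls, so both hydroxyls are freed without base and C6 should not epimerise.

**Compound list**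

1 | 12-bromododecan-1-ol | OCCCCCCCCCCCCBr | starting material
2 | (12-hydroxydodecyl)triphenylphosphonium bromide | OCCCCCCCCCCCC[P+](c1ccccc1)(c1ccccc1)c1ccccc1.[Br-] | intermediate
3 | heptanal | CCCCCCC=O | starting material
4 | sodium 12-(triphenylphosphoranylidene)dodecan-1-olate (ylide alkoxide) | [Na+].[O-]CCCCCCCCCCCC=P(c1ccccc1)(c1ccccc1)c1ccccc1 | intermediate
5 | (Z)-nonadec-12-en-1-ol | OCCCCCCCCCCC/C=C\CCCCCC | intermediate
6 | (Z)-nonadec-12-enal | O=CCCCCCCCCCC/C=C\CCCCCC | intermediate
7 | (Z)-2-methylenenonadec-12-enal | C=C(C=O)CCCCCCCCC/C=C\CCCCCC | intermediate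
8 | (E)-4-methoxybut-3-en-2-one | CO/C=C/C(C)=O | starting material
9 | benzylamine | NCc1ccccc1 | starting material
10 | (Z)-4-(benzylamino)but-3-en-2-one | CC(=O)/C=C\NCc1ccccc1 | intermediate
11 | methyl benzyl[(E)-3-oxobut-1-en-1-yl]carbamate | COC(=O)N(Cc1ccccc1)/C=C/C(C)=O | intermediate
12 | methyl benzyl[(E)-3-(trimethylsilyloxy)buta-1,3-dien-1-yl]carbamate | COC(=O)N(Cc1ccccc1)/C=C/C(=C)O[Si](C)(C)C | intermediate
13 | methyl benzyl[(E)-4-acetoxy-3-oxobut-1-en-1-yl]carbamate | COC(=O)N(Cc1ccccc1)/C=C/C(=O)COC(C)=O | intermediate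
14 | methyl benzyl[(1E,3Z)-4-acetoxy-3-(tert-butyldimethylsilyloxy)buta-1,3-dien-1-yl]carbamate | COC(=O)N(Cc1ccccc1)/C=C/C(O[Si](C)(C)C(C)(C)C)=C/OC(C)=O | intermediate
15 | methyl benzyl[(1S,4S,6R)-4-acetoxy-3-(tert-butyldimethylsilyloxy)-6-formyl-6-[(Z)-heptadec-10-en-1-yl]cyclohex-2-en-1-yl]carbamate | O=C[C@]1(CCCCCCCCC/C=C\CCCCCC)C[C@H](OC(C)=O)C(O[Si](C)(C)C(C)(C)C)=C[C@@H]1N(Cc2ccccc2)C(=O)OC | intermediate
16 | methyl benzyl[(1S,2R,4S)-4-acetoxy-2-formyl-2-[(Z)-heptadec-10-en-1-yl]-5-oxocyclohexyl]carbamate | O=C[C@]1(CCCCCCCCC/C=C\CCCCCC)C[C@H](OC(C)=O)C(=O)C[C@@H]1N(Cc2ccccc2)C(=O)OC | intermediate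
17 | (1S,5R)-5-formyl-5-[(Z)-heptadec-10-en-1-yl]-2-oxocyclohex-3-en-1-yl acetate | O=C[C@]1(CCCCCCCCC/C=C\CCCCCC)C[C@H](OC(C)=O)C(=O)C=C1 | intermediate
18 | (1S,5R)-5-(formyloxy)-5-[(Z)-heptadec-10-en-1-yl]-2-oxocyclohex-3-en-1-yl acetate | O=CO[C@]1(CCCCCCCCC/C=C\CCCCCC)C[C@H](OC(C)=O)C(=O)C=C1 | intermediate
19 | (4R,6S)-4-[(Z)-heptadec-10-en-1-yl]-4,6-dihydroxycyclohex-2-en-1-one | CCCCCC/C=C\CCCCCCCCC[C@]1(O)C=CC(=O)[C@@H](O)C1 | target

**Step count**

Total: 12 steps. Longest linear sequence: 8 steps (steps 1–4 then 9–12; the diene branch, steps 5–8 then 9–12, is equally long).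

**Steps most likely to fail**

Step 9. The acetoxy group makes the reacting diene terminus more hindered and less electron-rich than in the parent diene. Cycloaddition to the α-branched acrolein may then be slow enough for adventitious hydrolysis of the diene to win, or the endo and facial discrimination of the chromium complex may erode. The fallback changes the activation mode from Lewis acid catalysis on a carbamate diene to hydrogen-bond catalysis on the more nucleophilic dialkylamino diene, a known enantioselective Diels–Alder manifold for 2-alkylacroleins. It sets out from acrolein 7 and the commercial diene (E)-3-(tert-butyldimethylsilyloxy)-N,N-dimethylbuta-1,3-dien-1-amine (CN(C)/C=C/C(=C)O[Si](C)(C)C(C)(C)C). Pb(OAc)4 in CH2Cl2 at −40 °C should convert this diene into [(E)-4-(dimethylamino)-2-oxobut-3-en-1-yl] acetate F1. KHMDS and TBSCl in THF at −78 °C should then give (1E,3Z)-4-acetoxy-3-(tert-butyldimethylsilyloxy)-N,N-dimethylbuta-1,3-dien-1-amine F2. F2 and 7, with a tetra(1-naphthyl) TADDOL (20 mol %) in toluene at −78 °C, should give (1S,4S,5R)-2-(tert-butyldimethylsilyloxy)-4-(dimethylamino)-5-formyl-5-[(Z)-heptadec-10-en-1-yl]cyclohex-2-en-1-yl acetate F3. Aqueous HF in MeCN then hydrolyses the enol ether and expels dimethylamine as its ammonium ion, and the route is rejoined at enone 17.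

Step 11. The migrating carbon is attached to the electron-poor β-carbon of the enone, so the silyl peroxyacetal may lose hydride instead (giving the carboxylic acid) or dimerise to a cyclic peroxide. The fallback replaces the Baeyer–Villiger reaction by a carboxy inversion, which has no competing hydride shift and also proceeds with retention. It sets out from 17. NaClO2, NaH2PO4 and 2-methylbut-2-ene in t-BuOH–H2O (Pinnick oxidation) should give (1R,5S)-5-acetoxy-1-[(Z)-heptadec-10-en-1-yl]-4-oxocyclohex-2-ene-1-carboxylic acid F4. mCPBA (1.0 equiv) and DCC in CH2Cl2 at −20 °C, where acylation of the peracid should outrun epoxidation, give 3-chlorobenzoyl (1R,5S)-5-acetoxy-1-[(Z)-heptadec-10-en-1-yl]-4-oxocyclohex-2-ene-1-carbonyl peroxide F5. Warming F5 in MeCN should rearrange it to (1S,5R)-5-[(3-chlorobenzoyl)oxycarbonyloxy]-5-[(Z)-heptadec-10-en-1-yl]-2-oxocyclohex-3-en-1-yl acetate F6. Under the conditions of step 12, F6 loses the aroyl group, carbon dioxide and the acetate, and the route is rejoined at target 19.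

Step 7. Lead tetraacetate may attack the enamide carbon or over-oxidise, or the labile trimethylsilyl dienol ether may revert to 11 before it is oxidised. The fallback replaces the oxidative acetoxylation by halogenation and substitution. It sets out from 12, made from 11 as in step 7. NBS in THF at −78 °C should give methyl benzyl[(E)-4-bromo-3-oxobut-1-en-1-yl]carbamate F7. CsOAc in DMF at rt then displaces bromide by SN2 at the α-keto carbon, and the route is rejoined at 13.

**Further compounds**

F1 | step 9 | [(E)-4-(dimethylamino)-2-oxobut-3-en-1-yl] acetate | CN(C)/C=C/C(=O)COC(C)=O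
F2 | step 9 | (1E,3Z)-4-acetoxy-3-(tert-butyldimethylsilyloxy)-N,N-dimethylbuta-1,3-dien-1-amine | CN(C)/C=C/C(O[Si](C)(C)C(C)(C)C)=C/OC(C)=O
F3 | step 9 | (1S,4S,5R)-2-(tert-butyldimethylsilyloxy)-4-(dimethylamino)-5-formyl-5-[(Z)-heptadec-10-en-1-yl]cyclohex-2-en-1-yl acetate | O=C[C@]1(CCCCCCCCC/C=C\CCCCCC)C[C@H](OC(C)=O)C(O[Si](C)(C)C(C)(C)C)=C[C@@H]1N(C)C
F4 | step 11 | (1R,5S)-5-acetoxy-1-[(Z)-heptadec-10-en-1-yl]-4-oxocyclohex-2-ene-1-carboxylic acid | OC(=O)[C@]1(CCCCCCCCC/C=C\CCCCCC)C[C@H](OC(C)=O)C(=O)C=C1
F5 | step 11 | 3-chlorobenzoyl (1R,5S)-5-acetoxy-1-[(Z)-heptadec-10-en-1-yl]-4-oxocyclohex-2-ene-1-carbonyl peroxide | O=C(OOC(=O)c1cccc(Cl)c1)[C@]1(CCCCCCCCC/C=C\CCCCCC)C[C@H](OC(C)=O)C(=O)C=C1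
F6 | step 11 | (1S,5R)-5-[(3-chlorobenzoyl)oxycarbonyloxy]-5-[(Z)-heptadec-10-en-1-yl]-2-oxocyclohex-3-en-1-yl acetate | O=C(O[C@]1(CCCCCCCCC/C=C\CCCCCC)C[C@H](OC(C)=O)C(=O)C=C1)OC(=O)c1cccc(Cl)c1
F7 | step 7 | methyl benzyl[(E)-4-bromo-3-oxobut-1-en-1-yl]carbamate | COC(=O)N(Cc1ccccc1)/C=C/C(=O)CBr
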